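**Plan**

- Ring B is the phenol ring, numbered B1 (C–OAr), B2 (C–OH), B3 (C–OMe), B4 (CH), B5 (C with the three-carbon side chain), B6 (CH). It is cut at B1–B2 and B2–B3: the B2-OH/B3-OMe pair next to the B1 aryl ether is what a methoxycarbene carbon (B3) joined to one inserted CO (B2) gives when the resulting ketene closes onto a diene B4=B5–B6=B1 that ends in the aryloxy carbon.
- Further cuts: B3–B4 (dienyllithium + Cr(CO)6), the B1–O aryl ether bond (Chan–Lam coupling), B6=B1 (boron–Wittig olefination) and the B5–side-chain bond (carbomagnesiation of propargyl alcohol). Ring A is bought intact as 2,6-dimethoxy-4-propylphenol.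
- Forward: side-chain Grignard + propargyl alcohol → Z-iodoallyl alcohol → Z-iodoenal → dienylboronate → aryl dienyl ether → chromium carbene complex. Ring B is the only ring formed and arises in the penultimate step; debenzylation ends the route.
- Stereochemistry: the target has no stereocentre. The Z geometry at B4=B5 that ring closure needs comes from the copper-catalysed anti-carbomagnesiation (iodine cis to the carbinol carbon); the E geometry at B6=B1 comes from the boron–Wittig step and a retentive C–O coupling.

Key step: step 7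

Assumption: compounds 1, 3, 7, 9 and 11 are taken as commercial; because the target is achiral, only alkene geometry in the open-chain intermediates has to be controlled.

**Route**

Step 1
Reactants: 1 benzyl 3-bromopropyl ether
Product: 2 [3-(benzyloxy)propyl]magnesium bromide (used as its solution)
Conditions: Mg turnings, THF, rt to 40 °C
Reagents that add atoms: magnesium, [Mg]
Why: Grignard reagent formation by insertion of magnesium into a primary alkyl bromide is routine, and the remote benzyl ether is inert to it.

Step 2
Reactants: 2 [3-(benzyloxy)propyl]magnesium bromide (2.5 equiv); 3 propargyl alcohol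
Product: 5 (Z)-2-[3-(benzyloxy)propyl]-3-iodoprop-2-en-1-ol, via alkenylmagnesium alkoxide 4 (not isolated)
Conditions: CuI (10 mol %), THF, −10 °C to rt; then I2, −40 to 0 °C
Reagents that add atoms: iodine, II
Why: Copper-catalysed anti-carbomagnesiation of a propargylic magnesium alkoxide puts the alkyl group on the inner alkyne carbon and magnesium on the terminus on the alkoxide side (five-membered chelate), so iodinolysis with retention should place iodine cis to the hydroxymethyl group, which is the Z geometry later needed at B4=B5.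

Step 3
Reactants: 5 (Z)-2-[3-(benzyloxy)propyl]-3-iodoprop-2-en-1-ol
Product: 6 (Z)-2-[3-(benzyloxy)propyl]-3-iodoprop-2-enal
Conditions: activated MnO2, CH2Cl2, rt, dark; filtered and used at once
Reagents that add atoms: none
Why: Allylic alcohol oxidation with MnO2 is neutral and mild and is the usual entry to configurationally fragile Z-β-iodoenals, which are carried on without chromatography.

Step 4
Reactants: 6 (Z)-2-[3-(benzyloxy)propyl]-3-iodoprop-2-enal; 7 bis(pinacolato)borylmethane
Product: 8 2-[(1E,3Z)-3-[3-(benzyloxy)propyl]-4-iodobuta-1,3-dien-1-yl]-4,4,5,5-tetramethyl-1,3,2-dioxaborolane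
Conditions: 7, lithium 2,2,6,6-tetramethylpiperidide, THF, 0 °C; then 6, −78 °C to rt
Reagents that add atoms: none
Why: In the boron–Wittig olefination the lithiated geminal bis(boronate) adds to the aldehyde carbonyl and eliminates a borate to give the trans-alkenyl pinacol boronate, the hindered carbanion being expected to prefer 1,2-addition over attack at the iodine-bearing carbon.

Step 5
Reactants: 8 the dienyl pinacol boronate; 9 2,6-dimethoxy-4-propylphenol
Product: 10 2-{[(1E,3Z)-3-[3-(benzyloxy)propyl]-4-iodobuta-1,3-dien-1-yl]oxy}-1,3-dimethoxy-5-propylbenzene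
Conditions: Cu(OAc)2 (2 equiv), pyridine, 4 Å molecular sieves, CH2Cl2, dry air, rt; chromatography on Et3N-deactivated SiO2
Reagents that add atoms: none
Why: Chan–Lam oxidative C–O coupling of a phenol with an alkenylboron compound under divalent copper runs at room temperature with retention of alkene geometry and should leave the alkenyl iodide untouched, which a palladium- or monovalent-copper-catalysed halide coupling would not.

Step 6
Reactants: 10 the aryl iododienyl ether; 11 chromium hexacarbonyl
Product: 14 pentacarbonyl[(2Z,4E)-3-[3-(benzyloxy)propyl]-5-(2,6-dimethoxy-4-propylphenoxy)-1-methoxypenta-2,4-dien-1-ylidene]chromium, via dienyllithium 12 (not isolated), via lithium acylchromate 13 (not isolated)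
Conditions: t-BuLi (2 equiv), Et2O, −78 °C; Cr(CO)6, Et2O–THF, −78 to 0 °C; Me3OBF4, CH2Cl2, 0 °C, dark
Reagents that add atoms: trimethyloxonium tetrafluoroborate, C[O+](C)C.F[B-](F)(F)F
Why: In this Fischer carbene synthesis, iodine–lithium exchange with retention gives the Z-dienyllithium, which adds to a carbonyl ligand of Cr(CO)6 to form the acylchromate that the hard oxonium salt methylates on oxygen, so that B3 now and B2 in the next step both come from Cr(CO)6.

Step 7
Reactants: 14 the pentacarbonylchromium dienyl(methoxy)carbene complex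
Product: 17 4-[3-(benzyloxy)propyl]-2-(2,6-dimethoxy-4-propylphenoxy)-6-methoxyphenol, via dienylketene 15 (not isolated), via cyclohexadienone 16 (not isolated)
Conditions: hν (medium-pressure Hg lamp, Pyrex), CO (1 atm), THF, 20 °C; then air, SiO2 filtration
Reagents that add atoms: none
Why: Irradiation into the metal-to-ligand charge-transfer band should drive insertion of one carbonyl ligand of 14 into the Cr=C bond (bond B2–B3) and give the chromium-bound methoxy(dienyl)ketene 15. Because B4=B5 is Z, the ketene carbon lies next to the aryloxy-bearing terminus B1, and a thermal six-electron disrotatory electrocyclisation closes the six-membered ring B through bond B1–B2 to give cyclohexadienone 16, whose B1–H then moves to oxygen to give the phenol. The closest known reaction type is the photochemical ortho-benzannulation of chromium dienyl(alkoxy)carbene complexes to ortho-alkoxyphenols, a relative of the Dötz benzannulation, applied here to an open-chain diene with an aryloxy terminus. The sp3 centre formed at B1 in 16 is transient and is erased on aromatisation, so no stereocentre has to be controlled. The step needs the hydroxyl at B2 between aryloxy and methoxy and a diene that can close: the first follows from the mechanism, since the hydroxyl carbon can only be the inserted carbonyl next to the methoxycarbene carbon, and the second is secured by the Z geometry at B4=B5 from step 2 and by the E enol ether, which keeps the aryloxy group on the outside of the closing triene. The CO atmosphere only refills chromium, returning it as Cr(CO)6 and keeping it off the product arene.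

Step 8
Reactants: 17 the benzyl-protected phenol
Product: 18 2-(2,6-dimethoxy-4-propylphenoxy)-4-(3-hydroxypropyl)-6-methoxyphenol
Conditions: H2 (1 atm), Pd/C, EtOAc, rt
Reagents that add atoms: none
Why: Hydrogenolysis of a benzyl alkyl ether over Pd/C is standard, and the diaryl ether, the aryl methyl ethers and the phenol are stable to it.

**Compound list**

1 | benzyl 3-bromopropyl ether | BrCCCOCc1ccccc1 | starting material
2 | [3-(benzyloxy)propyl]magnesium bromide | Br[Mg]CCCOCc1ccccc1 | intermediate
3 | propargyl alcohol (prop-2-yn-1-ol) | C#CCO | starting material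
4 | bromomagnesium (Z)-2-[3-(benzyloxy)propyl]-3-(bromomagnesio)prop-2-en-1-olate | Br[Mg]/C=C(CCCOCc1ccccc1)\CO[Mg]Br | intermediate
5 | (Z)-2-[3-(benzyloxy)propyl]-3-iodoprop-2-en-1-ol | I/C=C(CCCOCc1ccccc1)\CO | intermediate
6 | (Z)-2-[3-(benzyloxy)propyl]-3-iodoprop-2-enal | I/C=C(CCCOCc1ccccc1)\C=O | intermediate
7 | bis(pinacolato)borylmethane, 2,2'-methylenebis(4,4,5,5-tetramethyl-1,3,2-dioxaborolane) | CC1(C)OB(CB2OC(C)(C)C(C)(C)O2)OC1(C)C | starting material
8 | 2-[(1E,3Z)-3-[3-(benzyloxy)propyl]-4-iodobuta-1,3-dien-1-yl]-4,4,5,5-tetramethyl-1,3,2-dioxaborolane | I/C=C(CCCOCc1ccccc1)\C=C\B1OC(C)(C)C(C)(C)O1 | intermediate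
9 | 2,6-dimethoxy-4-propylphenol | CCCc1cc(OC)c(O)c(OC)c1 | starting material
10 | 2-{[(1E,3Z)-3-[3-(benzyloxy)propyl]-4-iodobuta-1,3-dien-1-yl]oxy}-1,3-dimethoxy-5-propylbenzene | I/C=C(CCCOCc1ccccc1)\C=C\Oc1c(OC)cc(CCC)cc1OC | intermediate
11 | chromium hexacarbonyl | [C-]#[O+].[C-]#[O+].[C-]#[O+].[C-]#[O+].[C-]#[O+].[C-]#[O+].[Cr] | starting material
12 | [(1Z,3E)-2-[3-(benzyloxy)propyl]-4-(2,6-dimethoxy-4-propylphenoxy)buta-1,3-dien-1-yl]lithium | [Li]/C=C(CCCOCc1ccccc1)\C=C\Oc1c(OC)cc(CCC)cc1OC | intermediate
13 | lithium pentacarbonyl[(2Z,4E)-3-[3-(benzyloxy)propyl]-5-(2,6-dimethoxy-4-propylphenoxy)-1-oxidopenta-2,4-dien-1-ylidene]chromate | [Li+].[O-]C(=[Cr](=C=O)(=C=O)(=C=O)(=C=O)=C=O)/C=C(CCCOCc1ccccc1)\C=C\Oc1c(OC)cc(CCC)cc1OC | intermediate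
14 | pentacarbonyl[(2Z,4E)-3-[3-(benzyloxy)propyl]-5-(2,6-dimethoxy-4-propylphenoxy)-1-methoxypenta-2,4-dien-1-ylidene]chromium | COC(=[Cr](=C=O)(=C=O)(=C=O)(=C=O)=C=O)/C=C(CCCOCc1ccccc1)\C=C\Oc1c(OC)cc(CCC)cc1OC | intermediate
15 | (3Z,5E)-4-[3-(benzyloxy)propyl]-6-(2,6-dimethoxy-4-propylphenoxy)-2-methoxyhexa-1,3,5-trien-1-one (the dienylketene, drawn without the chromium carbonyl fragment to which it is bound when formed) | COC(=C=O)/C=C(CCCOCc1ccccc1)\C=C\Oc1c(OC)cc(CCC)cc1OC | intermediate
16 | 4-[3-(benzyloxy)propyl]-6-(2,6-dimethoxy-4-propylphenoxy)-2-methoxycyclohexa-2,4-dien-1-one (racemic, transient) | COC1=CC(CCCOCc2ccccc2)=CC(Oc2c(OC)cc(CCC)cc2OC)C1=O | intermediate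
17 | 4-[3-(benzyloxy)propyl]-2-(2,6-dimethoxy-4-propylphenoxy)-6-methoxyphenol | CCCc1cc(OC)c(Oc2cc(CCCOCc3ccccc3)cc(OC)c2O)c(OC)c1 | intermediate
18 | 2-(2,6-dimethoxy-4-propylphenoxy)-4-(3-hydroxypropyl)-6-methoxyphenol | CCCc1cc(OC)c(Oc2cc(CCCO)cc(OC)c2O)c(OC)c1 | target

**Step count and risks**

Total step count: 8. Longest linear sequence: 8 steps (1 to 18); compounds 3, 7, 9 and 11 enter as purchased materials.

Steps most likely to fail:

1. Step 7 (key step). The donor–acceptor dienylcarbene may lose its Z geometry at B4=B5 through its zwitterionic resonance form, or cyclise thermally onto the carbene carbon, before light-driven CO insertion occurs, so that ketene formation and six-ring closure are starved. Hydrolysis of the enol ether during handling is a further drain.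
Fallback: ring B is taken from an aromatic building block and the diaryl ether is made by Ullmann coupling. The fallback sets out from phenol 9 and comes back to the route at target 18. Phenol 9 would be coupled with 4-(benzyloxy)-3-bromo-5-methoxybenzaldehyde F1 (commercial, or from 5-bromovanillin and benzyl bromide with K2CO3) under CuI, N,N-dimethylglycine and Cs2CO3 in dioxane at 100 °C to give 4-(benzyloxy)-3-(2,6-dimethoxy-4-propylphenoxy)-5-methoxybenzaldehyde F2. Horner–Wadsworth–Emmons reaction with triethyl phosphonoacetate and NaH would give ethyl (E)-3-[4-(benzyloxy)-3-(2,6-dimethoxy-4-propylphenoxy)-5-methoxyphenyl]prop-2-enoate F3. Hydrogenation over Pd/C would saturate the alkene and remove the benzyl group to give ethyl 3-[3-(2,6-dimethoxy-4-propylphenoxy)-4-hydroxy-5-methoxyphenyl]propanoate F4, and LiAlH4 reduction of the ester would give 18.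

2. Step 5. Oxidation of the electron-rich, doubly ortho-substituted phenol by divalent copper, slow transmetalation of the pinacol boronate and protodeboronation may outrun C–O bond formation.
Fallback: the enol ether is made by Wittig olefination, without any copper-mediated C–O coupling. The fallback sets out from phenol 9 and aldehyde 6 and comes back at 10, bypassing steps 4 and 5. Phenol 9 would be alkylated with NaH and chloromethyl methyl sulfide to 1,3-dimethoxy-2-[(methylsulfanyl)methoxy]-5-propylbenzene F5, which sulfuryl chloride would convert into 2-(chloromethoxy)-1,3-dimethoxy-5-propylbenzene F6. Triphenylphosphine would then give [(2,6-dimethoxy-4-propylphenoxy)methyl]triphenylphosphonium chloride F7. Its ylide (NaN(SiMe3)2, THF, −78 °C) would be condensed with aldehyde 6 to give 10 together with its 1Z isomer 2-{[(1Z,3Z)-3-[3-(benzyloxy)propyl]-4-iodobuta-1,3-dien-1-yl]oxy}-1,3-dimethoxy-5-propylbenzene F8, which would be removed by chromatography.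

3. Step 6. Deprotonation next to the enol ether oxygen or at a benzylic position by t-BuLi may compete with halogen–lithium exchange, and the cis-dienyllithium may lose its geometry if it warms before it is trapped.
Fallback: the organolithium is generated by tin–lithium exchange instead of from the iodide with t-BuLi. The fallback sets out from 10 and comes back at dienyllithium 12. Iodide 10 would be stannylated with hexamethylditin and catalytic Pd(PPh3)4 in toluene at 80 °C to give [(1Z,3E)-2-[3-(benzyloxy)propyl]-4-(2,6-dimethoxy-4-propylphenoxy)buta-1,3-dien-1-yl]trimethylstannane F9. Methyllithium in THF at −78 °C would then give 12, which is carried on with Cr(CO)6 and Me3OBF4 as in step 6.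

**Further compounds**

F1 | step 7 | 4-(benzyloxy)-3-bromo-5-methoxybenzaldehyde | O=Cc1cc(Br)c(OCc2ccccc2)c(OC)c1
F2 | step 7 | 4-(benzyloxy)-3-(2,6-dimethoxy-4-propylphenoxy)-5-methoxybenzaldehyde | O=Cc1cc(Oc2c(OC)cc(CCC)cc2OC)c(OCc2ccccc2)c(OC)c1
F3 | step 7 | ethyl (E)-3-[4-(benzyloxy)-3-(2,6-dimethoxy-4-propylphenoxy)-5-methoxyphenyl]prop-2-enoate | CCOC(=O)/C=C/c1cc(Oc2c(OC)cc(CCC)cc2OC)c(OCc2ccccc2)c(OC)c1
F4 | step 7 | ethyl 3-[3-(2,6-dimethoxy-4-propylphenoxy)-4-hydroxy-5-methoxyphenyl]propanoate | CCOC(=O)CCc1cc(Oc2c(OC)cc(CCC)cc2OC)c(O)c(OC)c1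
F5 | step 5 | 1,3-dimethoxy-2-[(methylsulfanyl)methoxy]-5-propylbenzene | CSCOc1c(OC)cc(CCC)cc1OC
F6 | step 5 | 2-(chloromethoxy)-1,3-dimethoxy-5-propylbenzene | ClCOc1c(OC)cc(CCC)cc1OC
F7 | step 5 | [(2,6-dimethoxy-4-propylphenoxy)methyl]triphenylphosphonium chloride | [Cl-].CCCc1cc(OC)c(OC[P+](c2ccccc2)(c2ccccc2)c2ccccc2)c(OC)c1
F8 | step 5 | 2-{[(1Z,3Z)-3-[3-(benzyloxy)propyl]-4-iodobuta-1,3-dien-1-yl]oxy}-1,3-dimethoxy-5-propylbenzene | I/C=C(CCCOCc1ccccc1)\C=C/Oc1c(OC)cc(CCC)cc1OC
F9 | step 6 | [(1Z,3E)-2-[3-(benzyloxy)propyl]-4-(2,6-dimethoxy-4-propylphenoxy)buta-1,3-dien-1-yl]trimethylstannane | C[Sn](C)(C)/C=C(CCCOCc1ccccc1)\C=C\Oc1c(OC)cc(CCC)cc1OC
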